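**Plan**
1. Retrosynthetic cuts, in order: (i) the bond from arene ring A to the isobutyl-bearing methine (Michael disconnection; ring C leaves preformed as alkylidene triketone 16); (ii) in triketone ring B, the bond between the methine-bearing ring carbon and the neighbouring enol carbon (Claisen disconnection to an open 3,5-dioxo ester chain); (iii) the bond from ring A to the isopropyl-bearing methine (conjugate-addition disconnection to hexanoylphloroglucinol 3 and enone ester 8).
2. Enabling feature: ring B is a 4,4,6,6-tetramethylcyclohexane-1,3,5-trione. Because C-4 and C-6 are quaternary, the opened chain MeO2C–CMe2–CO–CMe2–CO–CH2– has one enolisable carbon (the future C-2), placed 1,5 to a non-enolisable ester carbonyl, so enolisation and ring closure can take only one course.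
3. Forward: 3 (one step from phloroglucinol) and 8 (three steps from dimethylketene dimer) are joined by an organocatalysed conjugate addition. In the same flask ring B is closed by a Claisen (Dieckmann) condensation that copies the Claisen ring closure of acylphloroglucinol polyketide biosynthesis. Ring C is added last as 16 (three steps from acetylphloroglucinol).
4. Stereochemistry: the isopropyl-bearing methine (R) is set by catalyst-controlled face selection in the conjugate addition of step 5, on a simple β-aryl ketone before ring B exists. The isobutyl-bearing methine (R) is set by catalyst control in the final Michael addition (step 9).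

Key step: step 5

Remark on the chemistry: the triketone rings are drawn as one enol tautomer and the descriptors (both methines R) refer to that drawing; a methine flanked by arene and triketone is treated as labile to retro-Michael fragmentation, so everything after ring B is formed is kept cold and near neutral.

**Step 1**
Reactants: 1 phloroglucinol (benzene-1,3,5-triol); 2 hexanoyl chloride
Product: 3 1-(2,4,6-trihydroxyphenyl)hexan-1-one
Conditions: AlCl3 (4 equiv), CH2Cl2/MeNO2 (1:1), 0 → 40 °C; then ice, 1 M HCl
Reagents that add atoms: none
Why: Friedel–Crafts acylation of the electron-rich triol, which stops at mono-C-acylation because the aluminium-chelated acyl group deactivates the ring and any aryl ester formed undergoes Fries rearrangement under the same conditions.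

**Step 2**
Reactants: 4 2,2,4,4-tetramethylcyclobutane-1,3-dione
Product: 5 methyl 2,2,4-trimethyl-3-oxopentanoate
Conditions: NaOMe (5 mol %), MeOH, 25 °C; AcOH quench, distillation
Reagents that add atoms: methanol (CO)
Why: base-catalysed alcoholysis of the strained non-enolisable 1,3-dione, in which methoxide adds to one carbonyl and ring strain drives the retro-Claisen C–C cleavage to the β-keto ester.

**Step 3**
Reactants: 5 methyl 2,2,4-trimethyl-3-oxopentanoate; 6 (2E)-4-methylpent-2-enal
Product: 7 methyl (6E)-5-hydroxy-2,2,4,4,8-pentamethyl-3-oxonon-6-enoate (racemic)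
Conditions: LiN(iPr)2 (1.05 equiv), THF, −78 °C; then 6, −78 °C; aq. NH4Cl at −78 °C
Reagents that add atoms: none
Why: aldol addition in which the isopropyl methine, the only enolisable position of 5, gives a lithium enolate that adds 1,2 to the enal at low temperature; the carbinol centre forms as a racemate and is removed by the oxidation of step 4.

**Step 4**
Reactants: 7 methyl (6E)-5-hydroxy-2,2,4,4,8-pentamethyl-3-oxonon-6-enoate
Product: 8 methyl (6E)-2,2,4,4,8-pentamethyl-3,5-dioxonon-6-enoate
Conditions: Dess–Martin periodinane (1.3 equiv), CH2Cl2, 0 → 25 °C
Reagents that add atoms: none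
Why: Dess–Martin oxidation of the secondary allylic alcohol under neutral conditions that avoid retro-aldol cleavage, the flanking quaternary carbon ruling out elimination so that the E-enone should be kept.

**Step 5**
Reactants: 3 1-(2,4,6-trihydroxyphenyl)hexan-1-one (2.0 equiv); 8 methyl (6E)-2,2,4,4,8-pentamethyl-3,5-dioxonon-6-enoate
Product: 10 4-[(1R)-1-(3-hexanoyl-2,4,6-trihydroxyphenyl)-2-methylpropyl]-5-hydroxy-2,2,6,6-tetramethylcyclohex-4-ene-1,3-dione, via keto ester 9 (not isolated)
Conditions: quinine-derived squaramide 3-[[3,5-bis(trifluoromethyl)phenyl]amino]-4-[[(8α,9S)-6′-methoxycinchonan-9-yl]amino]cyclobut-3-ene-1,2-dione (20 mol %), PhMe/THF (3:1), 25 °C; then THF, KN(SiMe3)2 (9 equiv), −78 → 0 °C; then cold 0.5 M HCl to pH 3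
Reagents that add atoms: none
Why: Proposed new method: the quinuclidine nitrogen turns 3 into a chiral ammonium phenoxide while the two squaramide N–H groups bind the non-enolisable 1,3-diketone of 8, and the phenoxide attacks the enone β-carbon (C-7) through arene carbon C-3 (Friedel–Crafts-type conjugate addition) to give, after rearomatisation, keto ester 9 in equilibrium with its cyclic hemiketal. KN(SiMe3)2 then deprotonates the phenols and C-6 of 9, the only enolisable carbon of the chain, and the potassium enolate attacks the ester carbonyl C-1, expels methoxide and forms the C-6–C-1 bond, the triketone being trapped at once as its enolate. The closest known reaction types are the amine–squaramide-catalysed Friedel–Crafts conjugate addition of phenols, naphthols and acylphloroglucinols to activated enones and alkylidene triketones, the Michael–Claisen construction of cyclohexane-1,3-diones (dimedone synthesis) and the Dieckmann condensation, and the closure itself imitates the Claisen cyclisation that closes phloroglucinol rings in polyketide biosynthesis. Ring B closes in the 6-(enolexo)-exo-trig mode, favoured by the two gem-dimethyl groups and driven to completion by deprotonation of the β-triketone. The one new stereocentre, the isopropyl-bearing methine, is set in the conjugate addition by the catalyst, attack on the Si face of C-7 giving the R configuration; if the quinine-derived catalyst prefers the other face its quinidine-derived pseudoenantiomer is used, and the centre, being β to the ketone and not yet next to a triketone, should not be affected by the base. The step needs mono- over bis-alkylation of 3 (excess of 3), C- over O-alkylation (the oxa-Michael adduct forms reversibly), a single regiochemistry of enolisation (guaranteed by the quaternary carbons C-2 and C-4 of the chain) and ring closure ahead of acyl transfer to the ortho phenoxide (complete enolisation at −78 °C with a non-nucleophilic base).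

**Step 6**
Reactants: 11 1-(2,4,6-trihydroxyphenyl)ethan-1-one
Product: 12 4-acetyl-5-hydroxy-2,2,6,6-tetramethylcyclohex-4-ene-1,3-dione
Conditions: NaOMe (6 equiv), MeI (6 equiv), MeOH, 0 °C → reflux; then 1 M HCl
Reagents that add atoms: iodomethane (CI)
Why: exhaustive dearomatising C-methylation of the acylphloroglucinol polyanion, two methyl groups entering at each of the two free ring carbons while the acetyl group blocks the third and keeps the product as a stable enolised triketone.

**Step 7**
Reactants: 12 4-acetyl-5-hydroxy-2,2,6,6-tetramethylcyclohex-4-ene-1,3-dione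
Product: 13 syncarpic acid (5-hydroxy-2,2,6,6-tetramethylcyclohex-4-ene-1,3-dione)
Conditions: 6 M HCl (aq), reflux
Reagents that add atoms: none
Why: acid-mediated retro-Claisen deacylation, in which water adds to the exocyclic acetyl carbonyl, the most accessible one, and the acetyl group leaves as acetic acid.

**Step 8**
Reactants: 13 syncarpic acid; 14 3-methylbutanal
Product: 16 4,4,6,6-tetramethyl-2-(3-methylbutylidene)cyclohexane-1,3,5-trione, via Mannich base 15 (not isolated)
Conditions: piperidine (1.1 equiv), CH2Cl2, 25 °C; then 1 M HCl (aq), 25 °C
Reagents that add atoms: none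
Why: Knoevenagel condensation through the Mannich base, from which acid removes piperidine by elimination to give the alkylidene triketone, to be used at once because it tautomerises and dimerises on standing.

**Step 9**
Reactants: 10 4-[(1R)-1-(3-hexanoyl-2,4,6-trihydroxyphenyl)-2-methylpropyl]-5-hydroxy-2,2,6,6-tetramethylcyclohex-4-ene-1,3-dione; 16 4,4,6,6-tetramethyl-2-(3-methylbutylidene)cyclohexane-1,3,5-trione (1.3 equiv)
Product: 17 target
Conditions: squaramide catalyst of step 5 (20 mol %), CH2Cl2, −20 °C; pH 4 buffer work-up
Reagents that add atoms: none
Why: Friedel–Crafts-type Michael addition of the last free arene carbon of 10 to the alkylidene triketone, the biomimetic coupling of acylphloroglucinols with alkylidene syncarpic acids in its catalytic enantioselective form, where the new methine (R) is set by catalyst-controlled face selection at the exocyclic alkene carbon (same catalyst as step 5 because both methines have the same spatial sense, the pseudoenantiomer being held in reserve) and the low temperature should suppress retro-Michael scrambling of the existing methine.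

**Compound list**
1 | phloroglucinol (benzene-1,3,5-triol) | Oc1cc(O)cc(O)c1 | starting material
2 | hexanoyl chloride | CCCCCC(=O)Cl | starting material
3 | 1-(2,4,6-trihydroxyphenyl)hexan-1-one | CCCCCC(=O)c1c(O)cc(O)cc1O | intermediate
4 | 2,2,4,4-tetramethylcyclobutane-1,3-dione (dimethylketene dimer) | CC1(C)C(=O)C(C)(C)C1=O | starting material
5 | methyl 2,2,4-trimethyl-3-oxopentanoate | COC(=O)C(C)(C)C(=O)C(C)C | intermediate
6 | (2E)-4-methylpent-2-enal | CC(C)/C=C/C=O | starting material
7 | methyl (6E)-5-hydroxy-2,2,4,4,8-pentamethyl-3-oxonon-6-enoate (racemic) | COC(=O)C(C)(C)C(=O)C(C)(C)C(O)/C=C/C(C)C | intermediate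
8 | methyl (6E)-2,2,4,4,8-pentamethyl-3,5-dioxonon-6-enoate | COC(=O)C(C)(C)C(=O)C(C)(C)C(=O)/C=C/C(C)C | intermediate
9 | methyl (7R)-7-(3-hexanoyl-2,4,6-trihydroxyphenyl)-2,2,4,4,8-pentamethyl-3,5-dioxononanoate (keto ester, not isolated) | CCCCCC(=O)c1c(O)cc(O)c([C@H](CC(=O)C(C)(C)C(=O)C(C)(C)C(=O)OC)C(C)C)c1O | intermediate
10 | 4-[(1R)-1-(3-hexanoyl-2,4,6-trihydroxyphenyl)-2-methylpropyl]-5-hydroxy-2,2,6,6-tetramethylcyclohex-4-ene-1,3-dione | CCCCCC(=O)c1c(O)cc(O)c([C@H](C2=C(O)C(C)(C)C(=O)C(C)(C)C2=O)C(C)C)c1O | intermediate
11 | 1-(2,4,6-trihydroxyphenyl)ethan-1-one | CC(=O)c1c(O)cc(O)cc1O | starting material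
12 | 4-acetyl-5-hydroxy-2,2,6,6-tetramethylcyclohex-4-ene-1,3-dione | CC(=O)C1=C(O)C(C)(C)C(=O)C(C)(C)C1=O | intermediate
13 | syncarpic acid (5-hydroxy-2,2,6,6-tetramethylcyclohex-4-ene-1,3-dione) | CC1(C)C(=O)C=C(O)C(C)(C)C1=O | intermediate
14 | 3-methylbutanal | CC(C)CC=O | starting material
15 | 5-hydroxy-2,2,6,6-tetramethyl-4-[3-methyl-1-(piperidin-1-yl)butyl]cyclohex-4-ene-1,3-dione (racemic Mannich base, not isolated) | CC(C)CC(N1CCCCC1)C1=C(O)C(C)(C)C(=O)C(C)(C)C1=O | intermediate
16 | 4,4,6,6-tetramethyl-2-(3-methylbutylidene)cyclohexane-1,3,5-trione | CC(C)CC=C1C(=O)C(C)(C)C(=O)C(C)(C)C1=O | intermediate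
17 | 1-hexanoyl-2,4,6-trihydroxybenzene carrying at C-3 a (1R)-1-(2-hydroxy-3,3,5,5-tetramethyl-4,6-dioxocyclohex-1-en-1-yl)-3-methylbutyl group and at C-5 a (1R)-1-(2-hydroxy-3,3,5,5-tetramethyl-4,6-dioxocyclohex-1-en-1-yl)-2-methylpropyl group | CCCCCC(=O)c1c(O)c([C@@H](CC(C)C)C2=C(O)C(C)(C)C(=O)C(C)(C)C2=O)c(O)c([C@H](C2=C(O)C(C)(C)C(=O)C(C)(C)C2=O)C(C)C)c1O | target

**Step count**
Total steps: 9. Longest linear sequence: 5 steps (steps 2, 3, 4, 5, 9).

**Steps most likely to fail**

1. Step 5 (Proposed new method). The conjugate addition may be too slow or poorly face-selective on a β-branched enone whose carbonyl is neopentyl-like. After it, acyl transfer from the chain to the ortho phenoxide (retro-Claisen cleavage) may outrun enolate ring closure. Fallback with known chemistry, setting out from 13 and 3 and coming back at 10: 13 is condensed with 2-methylpropanal and piperidine in CH2Cl2 to give the Mannich base 5-hydroxy-2,2,6,6-tetramethyl-4-[2-methyl-1-(piperidin-1-yl)propyl]cyclohex-4-ene-1,3-dione F1, which loses piperidine on treatment with 1 M HCl to give 4,4,6,6-tetramethyl-2-(2-methylpropylidene)cyclohexane-1,3,5-trione F2. Compound 3 (2 equiv) is then added to F2 under the squaramide catalyst in CH2Cl2 at −20 °C, a catalytic enantioselective Friedel–Crafts-type Michael addition of an acylphloroglucinol to an alkylidene triketone, which should give 10 directly.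

2. Step 9. Facial selectivity may be poor on a nucleophile that already carries an acidic triketone able to protonate the catalyst. Fallback, setting out from 10 and 16 and coming back at 17: the two are coupled without a chiral catalyst (THF, 0 °C, iPr2NEt 10 mol %), so that the configured isopropyl-bearing methine of 10 makes the two products diastereomers. Compound 17 is then separated by preparative HPLC from its epimer at the isobutyl-bearing methine, the (1S)-3-methylbutyl epimer of the target, F3. This replaces catalyst control by separation of diastereomers.

3. Step 3. The hindered lithium aldolate may undergo retro-aldol cleavage, its alkoxide may attack the methyl ester (lactonisation), or the enolate may add 1,4 to the enal. Fallback, setting out from 5 and coming back at 7: 5 is converted with LiN(iPr)2 and Me3SiCl (THF, −78 °C) into the silyl enol ether methyl 2,2,4-trimethyl-3-[(trimethylsilyl)oxy]pent-3-enoate F4. F4 is added to 6 in a Mukaiyama aldol reaction (TiCl4, CH2Cl2, −78 °C; aqueous work-up), which forms the same C–C bond under Lewis acid conditions without a free metal alkoxide and should give 7.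

**Further compounds**
F1 | step 5 | 5-hydroxy-2,2,6,6-tetramethyl-4-[2-methyl-1-(piperidin-1-yl)propyl]cyclohex-4-ene-1,3-dione (racemic Mannich base) | CC(C)C(N1CCCCC1)C1=C(O)C(C)(C)C(=O)C(C)(C)C1=O
F2 | step 5 | 4,4,6,6-tetramethyl-2-(2-methylpropylidene)cyclohexane-1,3,5-trione | CC(C)C=C1C(=O)C(C)(C)C(=O)C(C)(C)C1=O
F3 | step 9 | (1S)-3-methylbutyl epimer of the target | CCCCCC(=O)c1c(O)c([C@H](CC(C)C)C2=C(O)C(C)(C)C(=O)C(C)(C)C2=O)c(O)c([C@H](C2=C(O)C(C)(C)C(=O)C(C)(C)C2=O)C(C)C)c1O
F4 | step 3 | methyl 2,2,4-trimethyl-3-[(trimethylsilyl)oxy]pent-3-enoate | COC(=O)C(C)(C)C(O[Si](C)(C)C)=C(C)C
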